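Retrosynthesis (drimane-type numbering; chain C11–C16; C17 is the butenolide β-carbon): the chain is cut at C16–C17 (Suzuki–Miyaura), C15=C16 (boryl olefination), C12–C13 (B-alkyl Suzuki–Miyaura) and C11=C12 (Wittig). Ring B is then cut at C5–C6 and C9–C10 ([4+2]).
Enabling feature: H-5 and the C10 methyl are cis at the ring A/ring B fusion, which is what suprafacial addition across a C5=C10 alkene held in ring A would leave. Ring B (C5–C10) is a cyclohexene that a C6=C7–C8=C9 diene can supply.
Forward order: ring A is made by annulation and ring B closes in the Diels–Alder step. The C1 oxygen is then removed and the C11 aldehyde pulls the alkene into C8=C9. The chain grows by C12, then C13–C15, then C16, then the purchased butenolide ring.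
Stereochemistry: the C5/C10 relative configuration comes from the cycloaddition and the absolute configuration from a chiral boron Lewis acid. The C13=C14 geometry comes from anti hydroalumination–iodination and is carried on with retention. The C15=C16 geometry comes from an E-selective chromium olefination.

Key step: step 4

Shorthand: β is the face of the C10 methyl. Bic = (4aR,8aS)-2,5,5,8a-tetramethyl-3,4,4a,5,6,7,8,8a-octahydronaphthalen-1-yl, which is cis-fused (5R,10S in drimane numbering, H-5 and C10 methyl both β) with a C8=C9 alkene.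
Assumption: the (S)-configured oxazaborolidinium ion is taken to open the enone face that leads to the (5R,10S) series; the enone has no α-hydrogen, so the usual binding picture gives no safe forecast, and the sense is to be fixed by correlation of the first adduct, with the equally available (R)-catalyst used if it proves opposite.

Step 1
Reactants: 1 isobutyraldehyde; 2 pent-1-en-3-one
Product: 4 2,4,4-trimethylcyclohex-2-en-1-one, via 2,2-dimethyl-5-oxoheptanal 3 (not isolated)
Conditions: cat. H2SO4, toluene, 45 °C, then reflux (Dean–Stark)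
Reagents that add atoms: none
Why: Acid-catalysed Michael addition of the aldehyde enol to the vinyl ketone followed by intramolecular aldol condensation (Robinson-type annulation) is the standard one-pot entry to 4,4-dialkylcyclohexenones, and in 3 only the ethyl CH2 can close a six-membered ring onto the non-enolisable aldehyde, which places the methyl group on the α-carbon.

Step 2
Reactants: 5 (E)-3-methylpent-2-en-4-yn-1-ol
Product: 6 tert-butyl{[(E)-3-methylpent-2-en-4-yn-1-yl]oxy}diphenylsilane
Conditions: TBDPSCl, imidazole, CH2Cl2, 0 °C → rt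
Reagents that add atoms: tert-butyl(chloro)diphenylsilane, CC(C)(C)[Si](Cl)(c1ccccc1)c1ccccc1
Why: This is a standard silylation of a primary allylic alcohol, and the tert-butyldiphenylsilyl ether is chosen because its oxygen is a poor donor towards boron and because it resists strong acid and later silyl migration.

Step 3
Reactants: 6 tert-butyl{[(E)-3-methylpent-2-en-4-yn-1-yl]oxy}diphenylsilane
Product: 7 tert-butyl{[(E)-3-methylpenta-2,4-dien-1-yl]oxy}diphenylsilane
Conditions: H2 (1 atm), Pd on CaCO3 poisoned with Pb(OAc)2 (Lindlar catalyst), quinoline, hexane, 0 °C, stopped after 1 equiv H2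
Reagents that add atoms: none
Why: Lindlar semihydrogenation stops a terminal alkyne at the vinyl stage and leaves the trisubstituted E-alkene untouched, so it should deliver the E-diene whose CH2OSi group points outward in the s-cis conformer.

Step 4
Reactants: 4 2,4,4-trimethylcyclohex-2-en-1-one; 7 tert-butyl{[(E)-3-methylpenta-2,4-dien-1-yl]oxy}diphenylsilane
Product: 8 (4aR,8R,8aS)-8-{[(tert-butyldiphenylsilyl)oxy]methyl}-4,4,7,8a-tetramethyl-3,4,4a,5,8,8a-hexahydronaphthalen-1(2H)-one (endo adduct; H-5 and C10 methyl cis, C11 trans to that methyl, C7=C8 alkene)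
Conditions: (S)-3,3-diphenyl-1-(2-methylphenyl)tetrahydro-1H,3H-pyrrolo[1,2-c][1,3,2]oxazaborole (20 mol %), HN(SO2CF3)2 (17 mol %), 4 (2 equiv), slow addition of 7, CH2Cl2 (concentrated), −40 °C → rt
Reagents that add atoms: none
Why: Proposed new method: the N-protonated oxazaborolidine binds the C1 carbonyl oxygen of 4 and lowers the enone LUMO, so that a concerted but asynchronous [4+2] cycloaddition can run in which the free diene terminus C6 bonds early to the β-carbon C5 and C9 closes late onto the α-carbon C10. The closest known reactions are oxazaborolidinium-catalysed Diels–Alder additions to unhindered cyclic enones and aluminium-halide-catalysed additions of alkyl dienes to 2-methyl- and 4,4-dimethylcyclohexenone; an enantioselective addition to an enone blocked at both alkene carbons has not been shown. Ring B (C5–C10) closes as a six-membered ring by intermolecular suprafacial–suprafacial cycloaddition that forms C5–C6 and C9–C10 in one event. C5 and C10 are tied to each other because both new bonds reach one face of the ring A alkene, so H-5 and the C10 methyl must be cis, their absolute sense comes from the enone face that the aryl groups of the catalyst leave open, and the fusion cannot epimerise afterwards because C10 is quaternary and C5 is not α to the ketone. C9 follows from the E geometry of 7 and the endo position of the C1 carbonyl, which puts C11 trans to the angular methyl, and since this centre is erased in step 9 an exo share does no harm. The step needs C6-to-C5 regiochemistry, which the 1-substituent (ortho) effect of the CH2OSi group favours and the C4 gem-dimethyl group enforces by admitting only a CH2 terminus beside it, while the bulky, weakly basic silyl ether keeps O-11 from competing for boron.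

Step 5
Reactants: 8 the endo adduct (1-ketone)
Product: 9 (1S,4aR,8R,8aS)-8-{[(tert-butyldiphenylsilyl)oxy]methyl}-4,4,7,8a-tetramethyl-1,2,3,4,4a,5,8,8a-octahydronaphthalen-1-ol (1α-alcohol)
Conditions: LiAlH4, Et2O, 0 °C
Reagents that add atoms: none
Why: In this hydride reduction of a hindered ketone, attack should come from the convex face of the cis-decalin (the face of H-5 and the angular methyl) and give the 1α-alcohol, whose configuration is of no consequence because C1 becomes CH2 in step 7.

Step 6
Reactants: 9 the 1α-alcohol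
Product: 10 O-[(1S,4aR,8R,8aS)-8-{[(tert-butyldiphenylsilyl)oxy]methyl}-4,4,7,8a-tetramethyl-1,2,3,4,4a,5,8,8a-octahydronaphthalen-1-yl] 1H-imidazole-1-carbothioate
Conditions: 1,1'-thiocarbonyldiimidazole, cat. DMAP, toluene, 90 °C
Reagents that add atoms: 1,1'-thiocarbonyldiimidazole, S=C(n1ccnc1)n1ccnc1
Why: Thioacylation of the secondary alcohol under neutral conditions (first half of the Barton–McCombie deoxygenation) avoids a free alkoxide and hence silyl migration from O-11.

Step 7
Reactants: 10 the imidazole-1-carbothioate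
Product: 11 tert-butyl{[(1R,4aR,8aS)-2,5,5,8a-tetramethyl-1,4,4a,5,6,7,8,8a-octahydronaphthalen-1-yl]methoxy}diphenylsilane
Conditions: Bu3SnH, AIBN, toluene, 100 °C
Reagents that add atoms: none
Why: In the Barton–McCombie radical deoxygenation the stannyl radical adds to sulfur, the secondary C1 radical is released and takes hydrogen from Bu3SnH, and the C7=C8 alkene could be reached only through strained 4-exo or 5-endo modes and so should stay untouched.

Step 8
Reactants: 11 the deoxygenated silyl ether
Product: 12 [(1R,4aR,8aS)-2,5,5,8a-tetramethyl-1,4,4a,5,6,7,8,8a-octahydronaphthalen-1-yl]methanol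
Conditions: Bu4NF, THF, rt
Reagents that add atoms: none
Why: Fluoride cleavage of the silyl ether, driven by the strong silicon–fluorine bond, frees the primary C11 alcohol in a molecule that holds no other reactive group.

Step 9
Reactants: 12 the C11 alcohol
Product: 14 (4aR,8aS)-2,5,5,8a-tetramethyl-3,4,4a,5,6,7,8,8a-octahydronaphthalene-1-carbaldehyde (Bic-CHO), via unconjugated aldehyde 13 (not isolated)
Conditions: Dess–Martin periodinane, CH2Cl2, 0 °C → rt; then DBU (5 equiv), rt
Reagents that add atoms: none
Why: Dess–Martin oxidation gives the β,γ-unsaturated aldehyde, and DBU then removes the acidic H-9 and the dienolate is reprotonated at C7, so the alkene moves into the conjugated tetrasubstituted C8=C9 position (the α- to β-cyclocitral type of isomerisation) and the provisional C9 centre disappears.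

Step 10
Reactants: 14 Bic-CHO
Product: 15 (4aR,8aS)-1-ethenyl-2,5,5,8a-tetramethyl-3,4,4a,5,6,7,8,8a-octahydronaphthalene (Bic-CH=CH2)
Conditions: MePPh3Br, KOtBu, THF, 0 °C → rt
Reagents that add atoms: methyltriphenylphosphonium bromide, [Br-].C[P+](c1ccccc1)(c1ccccc1)c1ccccc1
Why: Wittig methylenation with the small non-stabilised ylide is known to work on hindered β-cyclocitral-type enals and adds C12 without touching the ring alkene.

Step 11
Reactants: 16 but-2-yne-1,4-diol
Product: 17 4-[(tert-butyldimethylsilyl)oxy]but-2-yn-1-ol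
Conditions: NaH (1 equiv), THF, 0 °C; then TBSCl (1 equiv), rt
Reagents that add atoms: tert-butyl(chloro)dimethylsilane, CC(C)(C)[Si](C)(C)Cl
Why: Monosilylation of a symmetrical diol through its sparingly soluble monosodium alkoxide tells the two ends apart.

Step 12
Reactants: 17 4-[(tert-butyldimethylsilyl)oxy]but-2-yn-1-ol
Product: 19 (Z)-4-[(tert-butyldimethylsilyl)oxy]-3-iodobut-2-en-1-ol, via cyclic sodium alkenylalanate 18 (not isolated)
Conditions: NaAlH2(OCH2CH2OCH3)2, THF, 0 °C → rt; then N-iodosuccinimide, −78 °C → 0 °C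
Reagents that add atoms: N-iodosuccinimide, O=C1CCC(=O)N1I; sodium bis(2-methoxyethoxy)aluminium dihydride (its atoms stay only in 18), [Na+].COCCO[AlH2-]OCCOC
Why: Alkoxide-directed anti hydroalumination of the propargylic alcohol places aluminium on the distal alkyne carbon inside a five-membered alanate, and iodinolysis with retention puts iodine cis to the CH2OH arm (future C15) and the CH2OTBS arm trans to it, which is the C13=C14 geometry of the target.

Step 13
Reactants: 15 Bic-CH=CH2; 19 (Z)-4-[(tert-butyldimethylsilyl)oxy]-3-iodobut-2-en-1-ol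
Product: 21 (E)-5-Bic-3-{[(tert-butyldimethylsilyl)oxy]methyl}pent-2-en-1-ol, via B-alkyl-9-BBN 20 (not isolated)
Conditions: 9-BBN, THF, rt; then 19, PdCl2(dppf) (5 mol %), AsPh3, Cs2CO3, DMF/H2O, rt
Reagents that add atoms: 9-borabicyclo[3.3.1]nonane (its boron and carbon atoms stay only in 20), [H]B1C2CCCC1CCC2
Why: Anti-Markovnikov hydroboration picks the monosubstituted vinyl group (the tetrasubstituted ring alkene is inert to 9-BBN), and the B-alkyl Suzuki–Miyaura coupling replaces iodine with retention, so C12–C13 forms with C12 cis to C15.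

Step 14
Reactants: 21 the allylic alcohol
Product: 22 (E)-5-Bic-3-{[(tert-butyldimethylsilyl)oxy]methyl}pent-2-enal
Conditions: MnO2, CH2Cl2, rt
Reagents that add atoms: none
Why: MnO2 oxidises the only free (allylic) alcohol under neutral conditions, which should keep the C13=C14 geometry.

Step 15
Reactants: 22 the enal
Product: 23 2-[(1E,3E)-6-Bic-4-{[(tert-butyldimethylsilyl)oxy]methyl}hexa-1,3-dien-1-yl]-4,4,5,5-tetramethyl-1,3,2-dioxaborolane
Conditions: CrCl2, LiI, Cl2CHB(pin), THF, rt
Reagents that add atoms: 2-(dichloromethyl)-4,4,5,5-tetramethyl-1,3,2-dioxaborolane, ClC(Cl)B1OC(C)(C)C(C)(C)O1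
Why: In this Takai–Utimoto-type boryl olefination the geminal dichromium species made from the dihalomethylboronate and divalent chromium adds to the aldehyde and eliminates to the E-alkenylboronate, which sets C15=C16 and adds C16.

Step 16
Reactants: 23 the dienylboronate; 24 4-bromofuran-2(5H)-one
Product: 25 4-[(1E,3E)-6-Bic-4-{[(tert-butyldimethylsilyl)oxy]methyl}hexa-1,3-dien-1-yl]furan-2(5H)-one
Conditions: Pd(PPh3)4 (5 mol %), K3PO4, THF/H2O, 40 °C
Reagents that add atoms: none
Why: This is a Suzuki–Miyaura coupling in which the β-bromobutenolide, a vinylogous acyl bromide, adds readily to zerovalent palladium, so C16–C17 forms with retention of both alkene geometries.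

Step 17
Reactants: 25 the silyl-protected trienyl butenolide
Product: 26 4-[(1E,3E)-6-Bic-4-(hydroxymethyl)hexa-1,3-dien-1-yl]furan-2(5H)-one (target, CNP0232848.3)
Conditions: HF·pyridine, pyridine, THF, 0 °C → rt
Reagents that add atoms: none
Why: Buffered fluoride cleavage of the primary allylic silyl ether avoids basic conditions and so should spare the butenolide and the triene.

Compound list
1 | isobutyraldehyde | CC(C)C=O | starting material
2 | pent-1-en-3-one | CCC(=O)C=C | starting material
3 | 2,2-dimethyl-5-oxoheptanal | CCC(=O)CCC(C)(C)C=O | intermediate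
4 | 2,4,4-trimethylcyclohex-2-en-1-one | CC1=CC(C)(C)CCC1=O | intermediate
5 | (E)-3-methylpent-2-en-4-yn-1-ol | C#C/C(C)=C/CO | starting material
6 | tert-butyl{[(E)-3-methylpent-2-en-4-yn-1-yl]oxy}diphenylsilane | C#C/C(C)=C/CO[Si](c1ccccc1)(c1ccccc1)C(C)(C)C | intermediate
7 | tert-butyl{[(E)-3-methylpenta-2,4-dien-1-yl]oxy}diphenylsilane | C=C/C(C)=C/CO[Si](c1ccccc1)(c1ccccc1)C(C)(C)C | intermediate
8 | (4aR,8R,8aS)-8-{[(tert-butyldiphenylsilyl)oxy]methyl}-4,4,7,8a-tetramethyl-3,4,4a,5,8,8a-hexahydronaphthalen-1(2H)-one | CC1=CC[C@@H]2C(C)(C)CCC(=O)[C@]2(C)[C@@H]1CO[Si](c3ccccc3)(c3ccccc3)C(C)(C)C | intermediate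
9 | (1S,4aR,8R,8aS)-8-{[(tert-butyldiphenylsilyl)oxy]methyl}-4,4,7,8a-tetramethyl-1,2,3,4,4a,5,8,8a-octahydronaphthalen-1-ol | CC1=CC[C@@H]2C(C)(C)CC[C@H](O)[C@]2(C)[C@@H]1CO[Si](c3ccccc3)(c3ccccc3)C(C)(C)C | intermediate
10 | O-(1S,4aR,8R,8aS)-decalinyl 1H-imidazole-1-carbothioate of 9 | CC1=CC[C@@H]2C(C)(C)CC[C@H](OC(=S)n3ccnc3)[C@]2(C)[C@@H]1CO[Si](c3ccccc3)(c3ccccc3)C(C)(C)C | intermediate
11 | tert-butyl{[(1R,4aR,8aS)-2,5,5,8a-tetramethyl-1,4,4a,5,6,7,8,8a-octahydronaphthalen-1-yl]methoxy}diphenylsilane | CC1=CC[C@@H]2C(C)(C)CCC[C@]2(C)[C@@H]1CO[Si](c3ccccc3)(c3ccccc3)C(C)(C)C | intermediate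
12 | [(1R,4aR,8aS)-2,5,5,8a-tetramethyl-1,4,4a,5,6,7,8,8a-octahydronaphthalen-1-yl]methanol | CC1=CC[C@@H]2C(C)(C)CCC[C@]2(C)[C@@H]1CO | intermediate
13 | (1R,4aR,8aS)-2,5,5,8a-tetramethyl-1,4,4a,5,6,7,8,8a-octahydronaphthalene-1-carbaldehyde | CC1=CC[C@@H]2C(C)(C)CCC[C@]2(C)[C@@H]1C=O | intermediate
14 | (4aR,8aS)-2,5,5,8a-tetramethyl-3,4,4a,5,6,7,8,8a-octahydronaphthalene-1-carbaldehyde | CC1=C(C=O)[C@@]2(C)CCCC(C)(C)[C@H]2CC1 | intermediate
15 | (4aR,8aS)-1-ethenyl-2,5,5,8a-tetramethyl-3,4,4a,5,6,7,8,8a-octahydronaphthalene | CC1=C(C=C)[C@@]2(C)CCCC(C)(C)[C@H]2CC1 | intermediate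
16 | but-2-yne-1,4-diol | OCC#CCO | starting material
17 | 4-[(tert-butyldimethylsilyl)oxy]but-2-yn-1-ol | OCC#CCO[Si](C)(C)C(C)(C)C | intermediate
18 | cyclic sodium alkenylalanate (five-membered O–Al–C13=C14–C15 ring, two 2-methoxyethoxy groups on aluminium) | [Na+].COCCO[Al-]1(OCCOC)OCC=C1CO[Si](C)(C)C(C)(C)C | intermediate
19 | (Z)-4-[(tert-butyldimethylsilyl)oxy]-3-iodobut-2-en-1-ol | OC/C=C(\I)CO[Si](C)(C)C(C)(C)C | intermediate
20 | 9-(2-Bic-ethyl)-9-borabicyclo[3.3.1]nonane | CC1=C(CCB3C4CCCC3CCC4)[C@@]2(C)CCCC(C)(C)[C@H]2CC1 | intermediate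
21 | (E)-5-Bic-3-{[(tert-butyldimethylsilyl)oxy]methyl}pent-2-en-1-ol | CC1=C(CC/C(=C\CO)CO[Si](C)(C)C(C)(C)C)[C@@]2(C)CCCC(C)(C)[C@H]2CC1 | intermediate
22 | (E)-5-Bic-3-{[(tert-butyldimethylsilyl)oxy]methyl}pent-2-enal | CC1=C(CC/C(=C\C=O)CO[Si](C)(C)C(C)(C)C)[C@@]2(C)CCCC(C)(C)[C@H]2CC1 | intermediate
23 | 2-[(1E,3E)-6-Bic-4-{[(tert-butyldimethylsilyl)oxy]methyl}hexa-1,3-dien-1-yl]-4,4,5,5-tetramethyl-1,3,2-dioxaborolane | CC1=C(CC/C(=C\C=C\B3OC(C)(C)C(C)(C)O3)CO[Si](C)(C)C(C)(C)C)[C@@]2(C)CCCC(C)(C)[C@H]2CC1 | intermediate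
24 | 4-bromofuran-2(5H)-one | O=C1C=C(Br)CO1 | starting material
25 | 4-[(1E,3E)-6-Bic-4-{[(tert-butyldimethylsilyl)oxy]methyl}hexa-1,3-dien-1-yl]furan-2(5H)-one | CC1=C(CC/C(=C\C=C\C3=CC(=O)OC3)CO[Si](C)(C)C(C)(C)C)[C@@]2(C)CCCC(C)(C)[C@H]2CC1 | intermediate
26 | 4-[(1E,3E)-4-(hydroxymethyl)-6-[(4aR,8aS)-2,5,5,8a-tetramethyl-3,4,4a,5,6,7,8,8a-octahydronaphthalen-1-yl]hexa-1,3-dien-1-yl]furan-2(5H)-one | CC1=C(CC/C(=C\C=C\C2=CC(=O)OC2)CO)[C@@]2(C)CCCC(C)(C)[C@H]2CC1 | target

Total step count: 17.
Longest linear sequence: 14 steps (from 5 through steps 2–10 and 13–17).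

Steps most likely to fail

Step 4. The doubly hindered enone may react so slowly that acid-induced ionisation or oligomerisation of the diene overtakes the cycloaddition. In addition, without an α-hydrogen on the enone the catalyst may tell the two faces apart poorly. The fallback uses known chemistry, sets out from 4 and 7 and returns at 9. It takes the absolute configuration from a resolution instead of from a catalyst. The cycloaddition is run without chiral information, with AlCl3 or EtAlCl2 in toluene or at about 12 kbar, as is known for 2-methyl- and 4,4-dimethylcyclohexenones. This should give 8 together with the mirror-image adduct ent-8 F1. LiAlH4 reduction as in step 5 gives 9 together with the mirror-image alcohol ent-9 F2. Esterification with (S)-O-methylmandelic acid (DCC, DMAP) gives two diastereomers, the (S)-O-methylmandelate of 9 F3 and the (S)-O-methylmandelate of ent-9 F4, which are separated by chromatography. DIBAL-H cleavage of F3 returns 9 as a single enantiomer.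

Step 13. Hydroboration next to the crowded C9 position may be slow, or the alkyl group may transfer slowly from boron to palladium. Either would let protodeboronation, β-hydride elimination or reduction of the alkenyl iodide take over. The fallback sets out from 15, returns at 26, and builds C13=C14 by olefination instead of cross-coupling.
- Borane 20 is oxidised (NaOH, H2O2) to 2-Bic-ethanol F5, which is converted (I2, PPh3, imidazole) into 2-Bic-ethyl iodide F6.
- F6 alkylates sodium triethyl phosphonoacetate to give ethyl 4-Bic-2-(diethoxyphosphoryl)butanoate F7.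
- Horner–Wadsworth–Emmons reaction of F7 with (E)-3-(tributylstannyl)propenal F8 (MnO2 oxidation of the commercial stannyl allyl alcohol) should give ethyl (2E,4E)-2-(2-Bic-ethyl)-5-(tributylstannyl)penta-2,4-dienoate F9. In F9 the ester stands trans to C15, as required.
- DIBAL-H gives (2E,4E)-2-(2-Bic-ethyl)-5-(tributylstannyl)penta-2,4-dien-1-ol F10.
- Stille coupling of F10 with 24 (Pd2(dba)3, AsPh3, DMF) gives 26 without any protecting group.

Step 15. The β,β-disubstituted enal may lose its C13=C14 geometry by reversible conjugate addition or enolisation in the presence of Lewis acidic trivalent chromium salts. Addition of the bulky dichromium reagent may also be slow. The fallback sets out from 22, returns at 25, and brings in C16 and the intact butenolide in one chromium-free olefination. Arbuzov reaction of 4-(bromomethyl)furan-2(5H)-one with P(OEt)3 gives diethyl [(5-oxo-2,5-dihydrofuran-3-yl)methyl]phosphonate F11. Its lithium anion (LiHMDS, THF, −78 °C) reacts with 22 in a vinylogous Horner–Wadsworth–Emmons reaction to give 25 directly.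

Further compounds
F1 | step 4 | ent-8, (4aS,8S,8aR)-8-{[(tert-butyldiphenylsilyl)oxy]methyl}-4,4,7,8a-tetramethyl-3,4,4a,5,8,8a-hexahydronaphthalen-1(2H)-one | CC1=CC[C@H]2C(C)(C)CCC(=O)[C@@]2(C)[C@H]1CO[Si](c3ccccc3)(c3ccccc3)C(C)(C)C
F2 | step 4 | ent-9, the (1R,4aS,8S,8aR)-alcohol | CC1=CC[C@H]2C(C)(C)CC[C@@H](O)[C@@]2(C)[C@H]1CO[Si](c3ccccc3)(c3ccccc3)C(C)(C)C
F3 | step 4 | (S)-O-methylmandelate of 9 | CC1=CC[C@@H]2C(C)(C)CC[C@H](OC(=O)[C@@H](OC)c3ccccc3)[C@]2(C)[C@@H]1CO[Si](c3ccccc3)(c3ccccc3)C(C)(C)C
F4 | step 4 | (S)-O-methylmandelate of ent-9 | CC1=CC[C@H]2C(C)(C)CC[C@@H](OC(=O)[C@@H](OC)c3ccccc3)[C@@]2(C)[C@H]1CO[Si](c3ccccc3)(c3ccccc3)C(C)(C)C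
F5 | step 13 | 2-Bic-ethanol | CC1=C(CCO)[C@@]2(C)CCCC(C)(C)[C@H]2CC1
F6 | step 13 | 2-Bic-ethyl iodide | CC1=C(CCI)[C@@]2(C)CCCC(C)(C)[C@H]2CC1
F7 | step 13 | ethyl 4-Bic-2-(diethoxyphosphoryl)butanoate (both epimers at C13) | CC1=C(CCC(C(=O)OCC)P(=O)(OCC)OCC)[C@@]2(C)CCCC(C)(C)[C@H]2CC1
F8 | step 13 | (E)-3-(tributylstannyl)propenal | O=C/C=C/[Sn](CCCC)(CCCC)CCCC
F9 | step 13 | ethyl (2E,4E)-2-(2-Bic-ethyl)-5-(tributylstannyl)penta-2,4-dienoate | CC1=C(CC/C(=C\C=C\[Sn](CCCC)(CCCC)CCCC)C(=O)OCC)[C@@]2(C)CCCC(C)(C)[C@H]2CC1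
F10 | step 13 | (2E,4E)-2-(2-Bic-ethyl)-5-(tributylstannyl)penta-2,4-dien-1-ol | CC1=C(CC/C(=C\C=C\[Sn](CCCC)(CCCC)CCCC)CO)[C@@]2(C)CCCC(C)(C)[C@H]2CC1
F11 | step 15 | diethyl [(5-oxo-2,5-dihydrofuran-3-yl)methyl]phosphonate | CCOP(=O)(CC1=CC(=O)OC1)OCC
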